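**Assumption:** compounds 1, 8, 16 and 20 and all reagents (including both antipodes of Ipc2BH, diethyl tartrate and Ru–TsDPEN) are taken as commercially available. Where a reagent antipode is named, it is the one intended to give the stated descriptor; the Brown (step 3) and Noyori (step 11) assignments are from the usual models and should be confirmed on first use. TBS = tert-butyldimethylsilyl.

## Retrosynthetic overview

1. The 15-membered carbocycle is closed last by RCM at the E-CH=CH between the gem-dimethyl carbon and the α-methyl ketone carbon.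
2. The α-methyl β,γ-enone comes from a ring aldehyde plus butadiene by a new stereocontrolled hydroacylation, so no secondary-alcohol oxidation is needed late.
3. The hemiketal pyran and its neighbouring carbinol come from a Au-catalysed 6-exo-dig cyclisation of an alkynyl diol, then OH-directed syn-dihydroxylation of the exocyclic enol ether, then esterification.
4. The alkynyl diol comes from a THF acetylide plus a cis-α-methyl-γ-lactone (ynone, then Noyori reduction).
5. The THF alkyne comes from geranyl acetate (reverse prenylation, Sharpless epoxidation/5-exo opening, glycol cleavage, Ohira–Bestmann). Ring order: THF, then hemiketal THP, then macrocycle.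

## Route

**West fragment**

Step 1
Reactants: 1, geranyl acetate
Product: 2, 6,7-epoxygeranyl acetate (racemic epoxide)
Conditions: mCPBA, CH2Cl2, 0 °C
Reagents that add atoms: mCPBA, O=C(OO)c1cccc(Cl)c1
Why: Prilezhaev epoxidation takes the electron-rich remote trisubstituted alkene, not the acetoxy-deactivated allylic one.

Step 2
Reactants: 2, 6,7-epoxygeranyl acetate
Product: 3, (2E)-3-methyl-6-oxohex-2-en-1-yl acetate
Conditions: H5IO6, THF–H2O, 0 °C to rt
Reagents that add atoms: water, O (hydrolytic epoxide opening; the carbonyl O is the former epoxide O or water O)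
Why: Periodic acid opens the epoxide and cleaves the glycol to the aldehyde and acetone (oxidative glycol cleavage), leaving the E-allylic acetate intact.

Step 3
Reactants: 3, (2E)-3-methyl-6-oxohex-2-en-1-yl acetate
Product: 4, (2E,6S)-3,7,7-trimethylnona-2,8-diene-1,6-diol
Conditions: (+)-Ipc2BH [from (−)-α-pinene], 3-methylbuta-1,2-diene, THF, −25 °C; then 3, −78 °C; then NaOH, H2O2, MeOH–H2O, rt (also cleaves the acetate)
Reagents that add atoms: 3-methylbuta-1,2-diene, CC(C)=C=C
Why: Brown asymmetric allylboration (tert-prenylation) through a closed chair transition state with allylic transposition builds the gem-dimethyl quaternary carbon and sets the 6S carbinol under Ipc control.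

Step 4
Reactants: 4, (2E,6S)-3,7,7-trimethylnona-2,8-diene-1,6-diol
Product: 5, (1S)-1-[(2R,5S)-2-methyl-5-(2-methylbut-3-en-2-yl)oxolan-2-yl]ethane-1,2-diol
Conditions: Ti(OiPr)4, L-(+)-DET, t-BuOOH, 4 Å MS, CH2Cl2, −20 °C; then CSA (cat.), rt
Reagents that add atoms: tert-butyl hydroperoxide, CC(C)(C)OO
Why: Sharpless asymmetric epoxidation gives the (2S,3S)-epoxy alcohol (as for geraniol), and acid-catalysed 5-exo opening by the 6-OH at the tertiary carbon with inversion sets the R quaternary centre of the 2,5-cis THF.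

Step 5
Reactants: 5, THF diol
Product: 6, (2R,5S)-2-methyl-5-(2-methylbut-3-en-2-yl)oxolane-2-carbaldehyde
Conditions: NaIO4, THF–H2O, 0 °C
Reagents that add atoms: none
Why: Periodate glycol cleavage gives a non-enolisable aldehyde, so the quaternary centre cannot epimerise.

Step 6
Reactants: 6, THF aldehyde
Product: 7, (2R,5S)-2-ethynyl-2-methyl-5-(2-methylbut-3-en-2-yl)oxolane
Conditions: Ohira–Bestmann reagent, K2CO3, MeOH, 0 °C to rt
Reagents that add atoms: dimethyl (1-diazo-2-oxopropyl)phosphonate, CC(=O)C(=[N+]=[N-])P(=O)(OC)OC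
Why: Seyferth–Gilbert homologation converts the aldehyde into the terminal alkyne under mild base.

**East fragment**

Step 7
Reactants: 8, (5R)-5-(hydroxymethyl)oxolan-2-one
Product: 9, (5R)-5-(TBS-oxymethyl)oxolan-2-one
Conditions: TBSCl, imidazole, DMF, rt
Reagents that add atoms: TBSCl, CC(C)(C)[Si](C)(C)Cl
Why: Standard silylation of the primary alcohol.

Step 8
Reactants: 9, TBS lactone
Product: 10, (5R)-5-(TBS-oxymethyl)-3-methylideneoxolan-2-one
Conditions: LDA, THF, −78 °C; CH2=NMe2+ I−; then MeI, MeOH; aq. NaHCO3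
Reagents that add atoms: Eschenmoser's salt, C=[N+](C)C.[I-]
Why: Mannich reaction of the lactone enolate followed by quaternisation and elimination gives the α-methylene lactone.

Step 9
Reactants: 10, α-methylene lactone
Product: 11, (3R,5R)-5-(TBS-oxymethyl)-3-methyloxolan-2-one (cis)
Conditions: H2 (1 atm), 10% Pd/C, EtOAc, rt
Reagents that add atoms: none
Why: Heterogeneous hydrogenation delivers H to the face opposite the CH2OTBS group, giving the cis (3R) methyl lactone (minor trans isomer removed by chromatography).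

**Union and endgame**

Step 10
Reactants: 7, THF alkyne; 11, cis-methyl lactone
Product: 12, (4R,6R)-7-(TBS-oxy)-6-hydroxy-4-methyl-1-[(2R,5S)-2-methyl-5-(2-methylbut-3-en-2-yl)oxolan-2-yl]hept-1-yn-3-one
Conditions: 7, n-BuLi, THF, −78 °C; BF3·OEt2; then 11, −78 °C; NH4Cl quench
Reagents that add atoms: none (both reactants are incorporated)
Why: BF3-mediated acylation of the lithium acetylide by the lactone (Yamaguchi-type) stops at the ynone and frees the secondary OH needed for the pyran.

Step 11
Reactants: 12, hydroxy ynone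
Product: 13, (3R,4R,6R)-7-(TBS-oxy)-4-methyl-1-[(2R,5S)-2-methyl-5-(2-methylbut-3-en-2-yl)oxolan-2-yl]hept-1-yne-3,6-diol
Conditions: Ru[(R,R)-TsDPEN](p-cymene) (3 mol%), i-PrOH, rt
Reagents that add atoms: none
Why: Noyori asymmetric transfer hydrogenation of the ynone sets the 3R propargylic carbinol under catalyst control, without base and without touching alkyne or alkene.

Step 12
Reactants: 13, alkynyl diol
Product: 14, (2Z,3R,4R,6R)-6-(TBS-oxymethyl)-4-methyl-2-{[(2R,5S)-2-methyl-5-(2-methylbut-3-en-2-yl)oxolan-2-yl]methylidene}oxan-3-ol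
Conditions: [JohnPhosAu(MeCN)]SbF6 (2 mol%), THF, 0 °C to rt; Et3N quench
Reagents that add atoms: none
Why: Gold(I)-catalysed 6-exo-dig hydroalkoxylation by the only hydroxyl that can reach (anti-oxyauration, then protodeauration) gives the Z exocyclic enol ether with the allylic OH axial.

Step 13
Reactants: 14, Z-enol ether
Product: 15, (2S,3R,4R,6R)-6-(TBS-oxymethyl)-2-{(S)-hydroxy[(2R,5S)-2-methyl-5-(2-methylbut-3-en-2-yl)oxolan-2-yl]methyl}-4-methyloxane-2,3-diol (hemiketal, axial OH)
Conditions: OsO4 (1.05 equiv), TMEDA (1.1 equiv), CH2Cl2, −78 °C; then ethylenediamine, aq. NaHSO3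
Reagents that add atoms: osmium tetroxide, O=[Os](=O)(=O)=O
Why: Donohoe hydrogen-bond-directed dihydroxylation delivers osmium to the face of the electron-rich Z-enol ether syn to the axial allylic OH, which gives the S carbinol, and the hemiketal settles as the axial-OH anomer; the hindered vinyl group is much slower.

Step 14
Reactants: 15, hemiketal triol; 16, (2E)-3-methylpent-2-enoic acid
Product: 17, (2R,3R,4R,6R)-6-(TBS-oxymethyl)-2-hydroxy-2-{(S)-hydroxy[(2R,5S)-2-methyl-5-(2-methylbut-3-en-2-yl)oxolan-2-yl]methyl}-4-methyloxan-3-yl (2E)-3-methylpent-2-enoate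
Conditions: 16, 2,4,6-Cl3C6H2COCl, Et3N, toluene; then 15, DMAP, 0 °C to rt
Reagents that add atoms: (2E)-3-methylpent-2-enoic acid (16), CC/C(C)=C/C(=O)O
Why: Yamaguchi esterification takes the ring secondary OH, because the other secondary OH sits between two fully substituted carbons and the hemiketal OH is tertiary.

Step 15
Reactants: 17, TBS ester
Product: 18, the corresponding 6-(hydroxymethyl) compound
Conditions: HF·pyridine, pyridine, THF, 0 °C to rt
Reagents that add atoms: none
Why: Buffered fluoride desilylation of a primary TBS ether leaves the ester and hemiketal alone.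

Step 16
Reactants: 18, primary alcohol
Product: 19, the corresponding 6-formyl compound (α-alkoxy aldehyde)
Conditions: TEMPO (cat.), PhI(OAc)2, CH2Cl2, rt
Reagents that add atoms: none
Why: TEMPO/BAIB oxidation is selective for the primary alcohol over the hindered secondary and tertiary hydroxyls, and the formyl group stays equatorial.

Step 17
Reactants: 19, ring aldehyde; 20, buta-1,3-diene
Product: 21, (2R,3R,4R,6R)-2-hydroxy-2-{(S)-hydroxy[(2R,5S)-2-methyl-5-(2-methylbut-3-en-2-yl)oxolan-2-yl]methyl}-4-methyl-6-[(2S)-2-methylbut-3-enoyl]oxan-3-yl (2E)-3-methylpent-2-enoate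
Conditions: butadiene (5 equiv), RuH2(CO)(PPh3)3 (5 mol%), chiral SEGPHOS-type bisphosphine (5 mol%), chiral BINOL-phosphoric acid (5 mol%), THF, 60 °C, sealed tube (catalyst antipode selected to give the 2S acyl side chain)
Reagents that add atoms: buta-1,3-diene (20), C=CC=C
Why: Proposed new method: Ru–H adds to butadiene to give a crotyl–Ru species that adds to the aldehyde through a closed chair transition state of the (E)-σ-crotyl isomer (anti addition, with the chiral ligand/phosphate matched to the Felkin–Anh/Cornforth preference of the α-alkoxy aldehyde, which together fix the α-methyl carbon as S), and with no hydrogen donor present the homoallylic Ru alkoxide undergoes β-hydride elimination to release the β,γ-enone and regenerate Ru–H; the closest known reaction types are Ru-catalysed diene hydroacylation (racemic β,γ-enones) and Ru-catalysed butadiene crotylation.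

Step 18
Reactants: 21, diene ketone
Product: 22, tonantzitlolone A
Conditions: Grubbs II (15 mol%), 1,4-benzoquinone (cat.), CH2Cl2 (1 mM), 40 °C
Reagents that add atoms: none
Why: Ring-closing metathesis of the two monosubstituted alkenes expels ethylene and gives the E alkene favoured in the 15-membered ring, while benzoquinone suppresses Ru–H isomerisation or epimerisation of the α-methyl β,γ-enone.

## Compound list

1 | geranyl acetate, (2E)-3,7-dimethylocta-2,6-dien-1-yl acetate | CC(C)=CCC/C(C)=C/COC(C)=O | starting material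
2 | (2E)-6,7-epoxy-3,7-dimethyloct-2-en-1-yl acetate (racemic epoxide) | CC1(C)OC1CC/C(C)=C/COC(C)=O | intermediate
3 | (2E)-3-methyl-6-oxohex-2-en-1-yl acetate | O=CCC/C(C)=C/COC(C)=O | intermediate
4 | (2E,6S)-3,7,7-trimethylnona-2,8-diene-1,6-diol | C=CC(C)(C)[C@@H](O)CC/C(C)=C/CO | intermediate
5 | (1S)-1-[(2R,5S)-2-methyl-5-(2-methylbut-3-en-2-yl)oxolan-2-yl]ethane-1,2-diol | OC[C@H](O)[C@@]1(C)CC[C@H](O1)C(C)(C)C=C | intermediate
6 | (2R,5S)-2-methyl-5-(2-methylbut-3-en-2-yl)oxolane-2-carbaldehyde | O=C[C@@]1(C)CC[C@H](O1)C(C)(C)C=C | intermediate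
7 | (2R,5S)-2-ethynyl-2-methyl-5-(2-methylbut-3-en-2-yl)oxolane | C#C[C@@]1(C)CC[C@H](O1)C(C)(C)C=C | intermediate
8 | (5R)-5-(hydroxymethyl)oxolan-2-one | OC[C@H]1CCC(=O)O1 | starting material
9 | (5R)-5-(TBS-oxymethyl)oxolan-2-one | CC(C)(C)[Si](C)(C)OC[C@H]1CCC(=O)O1 | intermediate
10 | (5R)-5-(TBS-oxymethyl)-3-methylideneoxolan-2-one | CC(C)(C)[Si](C)(C)OC[C@H]1CC(=C)C(=O)O1 | intermediate
11 | (3R,5R)-5-(TBS-oxymethyl)-3-methyloxolan-2-one | CC(C)(C)[Si](C)(C)OC[C@H]1C[C@@H](C)C(=O)O1 | intermediate
12 | (4R,6R)-7-(TBS-oxy)-6-hydroxy-4-methyl-1-[(2R,5S)-2-methyl-5-(2-methylbut-3-en-2-yl)oxolan-2-yl]hept-1-yn-3-one | CC(C)(C)[Si](C)(C)OC[C@H](O)C[C@@H](C)C(=O)C#C[C@@]1(C)CC[C@H](O1)C(C)(C)C=C | intermediate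
13 | (3R,4R,6R)-7-(TBS-oxy)-4-methyl-1-[(2R,5S)-2-methyl-5-(2-methylbut-3-en-2-yl)oxolan-2-yl]hept-1-yne-3,6-diol | CC(C)(C)[Si](C)(C)OC[C@H](O)C[C@@H](C)[C@@H](O)C#C[C@@]1(C)CC[C@H](O1)C(C)(C)C=C | intermediate
14 | (2Z,3R,4R,6R)-6-(TBS-oxymethyl)-4-methyl-2-{[(2R,5S)-2-methyl-5-(2-methylbut-3-en-2-yl)oxolan-2-yl]methylidene}oxan-3-ol | O[C@@H]1[C@H](C)C[C@H](CO[Si](C)(C)C(C)(C)C)O/C1=C\[C@@]2(C)CC[C@H](O2)C(C)(C)C=C | intermediate
15 | (2S,3R,4R,6R)-6-(TBS-oxymethyl)-2-{(S)-hydroxy[(2R,5S)-2-methyl-5-(2-methylbut-3-en-2-yl)oxolan-2-yl]methyl}-4-methyloxane-2,3-diol (same geometry at C2 as the target; the descriptor differs only through CIP priorities) | O[C@@H]1[C@H](C)C[C@H](CO[Si](C)(C)C(C)(C)C)O[C@]1(O)[C@@H](O)[C@@]2(C)CC[C@H](O2)C(C)(C)C=C | intermediate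
16 | (2E)-3-methylpent-2-enoic acid | CC/C(C)=C/C(=O)O | starting material
17 | (2R,3R,4R,6R)-6-(TBS-oxymethyl)-2-hydroxy-2-{(S)-hydroxy[(2R,5S)-2-methyl-5-(2-methylbut-3-en-2-yl)oxolan-2-yl]methyl}-4-methyloxan-3-yl (2E)-3-methylpent-2-enoate | CC/C(C)=C/C(=O)O[C@@H]1[C@H](C)C[C@H](CO[Si](C)(C)C(C)(C)C)O[C@]1(O)[C@@H](O)[C@@]2(C)CC[C@H](O2)C(C)(C)C=C | intermediate
18 | as 17 with 6-(hydroxymethyl) | CC/C(C)=C/C(=O)O[C@@H]1[C@H](C)C[C@H](CO)O[C@]1(O)[C@@H](O)[C@@]2(C)CC[C@H](O2)C(C)(C)C=C | intermediate
19 | as 17 with 6-formyl | CC/C(C)=C/C(=O)O[C@@H]1[C@H](C)C[C@H](C=O)O[C@]1(O)[C@@H](O)[C@@]2(C)CC[C@H](O2)C(C)(C)C=C | intermediate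
20 | buta-1,3-diene | C=CC=C | starting material
21 | as 17 with 6-[(2S)-2-methylbut-3-enoyl] | CC/C(C)=C/C(=O)O[C@@H]1[C@H](C)C[C@H](C(=O)[C@@H](C)C=C)O[C@]1(O)[C@@H](O)[C@@]2(C)CC[C@H](O2)C(C)(C)C=C | intermediate
22 | tonantzitlolone A | CC/C(C)=C/C(=O)O[C@@H]1[C@H](C)C[C@H]2O[C@]1(O)[C@@H](O)[C@@]1(C)CC[C@H](O1)C(C)(C)/C=C/[C@H](C)C2=O | target

## Summary

Total steps: 18. Longest linear sequence: 15 (steps 1–6, then 10–18).

Three steps most likely to fail:

- **Step 17 (new hydroacylation).** Risks are poor control of the labile α-methyl centre, isomerisation to the conjugated enone, or dehydrogenation of the free carbinol. Fallback (known chemistry): protect the hemiketal OH and adjacent OH of 17 as an acetonide, desilylate and oxidise to the aldehyde, run a Brown (E)-crotylboration (matched with the α-alkoxy aldehyde), oxidise the homoallylic alcohol with Dess–Martin periodinane, do the RCM, then remove the acetonide with mild acid.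
- **Step 13 (OH-directed dihydroxylation of the acid-sensitive enol ether).** Risks are wrong-face attack or enol ether hydrolysis. Fallback: make the carbinol by reduction instead of oxidation. Silylate both hydroxyls of 13, oxidise the alkyne to the 1,2-diketone (Au/N-oxide), unmask the diol so the hemiketal closes on the proximal ketone, and reduce the remaining ketone under chelation control (Zn(BH4)2 via the hemiketal OH chelate).
- **Step 18 (RCM of a neopentyl vinyl with an epimerisable α-methyl β,γ-enone).** Risks are slow closure, E/Z mixtures or epimerisation. Fallback: change the ring-closing bond. Join the two olefin termini intermolecularly first (Julia–Kocienski olefination or cross-metathesis on simpler fragments), then close the macrocycle by intramolecular Nozaki–Hiyama–Kishi addition of an iodoalkyne to the aldehyde at the acyloxy-bearing carbon, followed by ynone formation and Noyori reduction.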